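## Structural features

The target is a normal labdane: a trans-fused decalin (ring A = C1–C5/C10, ring B = C5–C10) that carries a 3-methylidenepent-4-enyl chain (C11–C16, a 2-substituted buta-1,3-diene) on C9 and, on C4, an axial CH2O group (C19) esterified with (Z)-4-hydroxycinnamic acid. Five stereocentres sit on the decalin (4S,5R,8R,9R,10S): the quaternary C4 and C10 flank C5, with C19 and the C20 methyl syn-diaxial, and C10 is followed directly by C9 (chain equatorial, β) and the tertiary C8 carbinol (hydroxyl equatorial, α; C17 methyl axial and syn to C20). The only other stereo-element is the Z double bond of the cinnamate. The fragile parts are that Z enoate (light, nucleophiles and the free phenoxide all open a path to the E isomer), the terminal conjugated diene (acid, radicals, dienophiles) and the tertiary C8 hydroxyl, which eliminates under acid and displaces any leaving group placed on C12. The real difficulty is twofold: the crowded C8–C9–C10 array with two methyl groups forced syn-diaxial, and the ring A triad C4–C5–C10 with two quaternary carbons, which has to be correct before ring B exists. C12 and C19 must also be told apart, because both pass through the CH2OH level. The key step uses the 1,2-relationship between the C8 carbinol carbon (O, CH3) and C9 with its two-carbon arm C11–C12: read backwards, this is the adduct of a C8 ketyl and the β-carbon of an enoate attached to C10, so ring B is opened at C8–C9.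

## Logic of the disconnections

**25 ⇒ 24.** The two O–Si bonds (phenol oxygen and O8) are cut. These are the only positions that need masking late in the route, and one fluoride treatment removes both. The forward step must be non-basic so that the Z enoate, the diene and the tertiary alcohol survive.

**24 ⇒ 21 + 23 (23 ⇐ 22).** The Cα=Cβ bond of the cinnamate is cut. Forming the Z alkene on the substrate avoids making, storing and activating a Z-configured acid, which is where isomerisation usually occurs. The aryl half reduces to 23, one step from 22. The forward step must give the Z isomer under kinetic control.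

**21 ⇒ 20.** The C19 O–acyl bond is cut. This leaves the diterpene alcohol 20 and a simple phosphonoacetic acid. The forward step must acylate a neopentyl, axial hydroxyl, which is the only free hydroxyl in 20.

**20 ⇒ 17 + 19 (19 ⇐ 18).** The C12–C13 bond is cut, so the whole diene comes from the four-carbon nucleophile 19, made from 18. The forward step is an sp3–sp2 coupling at a primary iodide that tolerates the free C19 hydroxyl. O8 must already be blocked; otherwise it would attack C12 and close a five-membered ether.

**17 ⇒ 16 ⇒ 15 ⇒ 14.** No skeletal bond is cut: C12–I goes back to C12–OH, both CH2OH groups go back to esters, and the O8–Si bond is removed. This lets C12 and C19 arrive together from the ring-closing step. The forward steps must protect O8 before C12 is activated and must distinguish two primary alcohols by hindrance alone.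

**14 ⇒ 13.** The C8–C9 bond is cut and ring B is opened, removing C8 and C9 as stereocentres. 13 is a monocyclic ring A compound with a methyl ketone arm on C5 and an E enoate on C10. The forward step must form the ketyl in the presence of an enoate and two esters, close a six-membered ring through a chair, and place O8 equatorial although this makes C17 and C20 syn-diaxial.

**13 ⇒ 12 ⇒ 11 ⇒ 10 ⇒ 9.** The C9=C11 bond is cut (to an aldehyde at C9), then the C6=C7 bond (to an aldehyde at C6); between them lie an oxidation and a hydrogenation that also removes the benzyl group. Both side arms thus reduce to one-carbon stubs on ring A. The forward olefinations must reach two very hindered aldehydes without epimerising C5 away from the equatorial arrangement.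

**9 ⇒ 7.** The C10–C20 bond and the C5–H bond are cut. The methyl group, and not the C9 carbon, is the group added last at C10, because a nucleophile is expected to enter on the face of the C4 ester. This gives C20 cis to C19, as required. The forward conjugate addition must create a quaternary centre with this facial preference, and the protonation must place the formyl group trans to C9.

**7 ⇒ 6 ⇒ 5.** The C5–C6 bond is cut (carbonylation), then the C5–O bond of the enol triflate. This returns the ring ketone. The forward steps must enolise towards C10 without losing the β-benzyloxy group, and must carbonylate a tetrasubstituted triflate.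

**5 ⇒ 4.** The C9–C10 bond is cut. C9 is introduced as a protected hydroxymethyl group by alkylating the only available enolate of 4. The new centre needs no control.

**4 ⇒ 2 ⇒ 1.** The C4–C18 bond is cut. The quaternary C4, the one stereocentre that is set by a chiral controller, comes from methylation of the chiral enamine 2 of the commercial keto ester 1. Every other centre is then set relative to C4.

## Other disconnections considered

**Alternative 1:** The cut removes C4–C5, C9–C10 and the C8–O bond together, leading back to the acyclic epoxy dienoic acid A2. In the forward step MeAlCl2 ionises the oxirane of A2 at C4, the two E alkenes add in turn through a chair–chair fold, and the carboxyl group captures the C8 cation to give the hydroxy lactone A1.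
- In favour: two rings, three bonds and the stereocentres C4, C5, C10, C9 and C8 would come from one oxirane and two alkene geometries, and the lactone is the masked O8/C12 pair.
- Against: A1 carries a 3β-hydroxyl that the target lacks, so it must be removed by radical deoxygenation (two more steps). The C19 oxygen must sit cis to the chain on the oxirane, which is the less accessible geometry and the harder one for asymmetric epoxidation. Lewis-acid cascades that end on a carboxylic acid tend to stop after one ring or end by elimination.
- Comparison: on structure this plan is better than the chosen one, since it builds both rings and needs no preformed ring A triad. On mechanism it is better at C8, because anti addition across an E alkene fixes O8 stereospecifically; it is worse in predictability of the cascade. On step economy the two are about equal once the deoxygenation is counted, and the endgame from C12 and C19 is the same in both.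

**Alternative 2:** The cut removes C5–C10 and C3–C4, leading back to the triene A4, an alkylidene malonate tethered through C6–C9 to a 1,3-diene. In the forward step an intramolecular Diels–Alder reaction of A4 closes rings A and B together to give the octalin A3, with the C9 centre steering the trans fusion.
- In favour: the assembly of A4 from small pieces is convergent, the dienophile is strongly activated, and C4 needs no asymmetric step at this stage.
- Against: the diene terminus C10 carries both the methyl group and the tether, so one of them must sit inside the s-cis diene, which slows the cycloaddition. The two esters on C4 must later be differentiated into CH3 and CH2O on the basis of axial/equatorial hindrance, which costs several redox steps. The C1=C2 bond must be hydrogenated. C8 still has to become the methyl carbinol; direct methyl addition to a C8 carbonyl would come from the α face and give the wrong epimer, so methylenation, epoxidation and hydride opening would be needed.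
- Comparison: on structure it is better (both rings and the C5/C10 relationship in one step). On mechanism it is equal or better for the ring fusion, since a concerted cycloaddition is predictable, but worse for C8, which it leaves open. On step economy it is worse than the chosen plan.

**Alternative 3:** The cut removes C7–C8 of ring B, leading back to the ring-contracted ketol A6, a trans-hydrindane with a 9α-hydroxyl and a 9β-acetyl group. In the forward step BF3·OEt2 holds the hydroxyl and the acetyl oxygen together, C7 shifts from C9 to C8, and the ring expands to the hydroxy ketone A5.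
- In favour: the C8 carbinol would be formed by a stereospecific 1,2-shift. On control of C8 this is better than the chosen plan. C19 is already at the alcohol level.
- Against: C9 is left as a ketone between two fully substituted carbons. The whole C11–C16 chain and the 9α-hydrogen would have to be added afterwards by olefination or addition at a neopentyl ketone, followed by reduction with stereocontrol. The ketol shift is reversible, and migration of C10 instead of C7 must be excluded. A6 itself needs three stereocentres and a tertiary acyloin, so it is no shorter than ring A of the chosen plan.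
- Comparison: on structure it is worse (no bond of the side chain is made). On mechanism it is equal in being substituent-controlled and better for C8. On step economy it is clearly worse.

Key step: step 11

Remarks before the steps:
- Stereochemical remark: 14–25 belong to the normal labdane series (4S,5R,8R,9R,10S; H5 and H9 α, C20 β, C19 the 4β carbon). 13 carries C4, C5 and C10 in the same spatial sense; its C10 descriptor reads R only because the vinyl carbon ranks below C5.
- Assumption: in the methylation of the lithiated L-valine tert-butyl ester enamine, the coordinating additive fixes the face that is attacked. Toluene with THF as ligand is taken to lead to the (S)-keto ester; HMPA as additive or D-valine tert-butyl ester is used if the sense is the opposite one.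
- Assumption: L-valine tert-butyl ester, 2-[bis(2,2,2-trifluoroethoxy)phosphoryl]acetic acid and chloroprene (as a stabilised solution) are taken as purchasable.

## Steps

Step 1
Reactants: 1 methyl 2-oxocyclohexane-1-carboxylate
Product: 2 methyl 2-{[(2S)-1-tert-butoxy-3-methyl-1-oxobutan-2-yl]amino}cyclohex-1-ene-1-carboxylate
Conditions: L-valine tert-butyl ester, BF3·OEt2 (cat.), toluene, reflux, Dean–Stark
Reagents that add atoms: L-valine tert-butyl ester, CC(C)[C@H](N)C(=O)OC(C)(C)C
Why: Condensation of a β-keto ester with a primary amine gives the hydrogen-bonded enamino ester; the valine ester is the chiral controller for step 2 and is recovered there.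

Step 2
Reactants: 2 methyl 2-{[(2S)-1-tert-butoxy-3-methyl-1-oxobutan-2-yl]amino}cyclohex-1-ene-1-carboxylate
Product: 4 methyl (1S)-1-methyl-2-oxocyclohexane-1-carboxylate, via alkylated imine 3 (not isolated)
Conditions: LiN(i-Pr)2, toluene–THF, −78 °C; MeI; then aq. AcOH–NaOAc, rt
Reagents that add atoms: iodomethane, CI
Why: Auxiliary-controlled alkylation of a lithiated chiral enamine of a β-keto ester: lithium is held by nitrogen and the two ester groups, the isopropyl group screens one face of C4, and iodomethane enters the other to set the quaternary C4 as S; mild hydrolysis of imine 3 frees 4 and returns the amino ester.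

Step 3
Reactants: 4 methyl (1S)-1-methyl-2-oxocyclohexane-1-carboxylate
Product: 5 methyl (1S)-3-[(benzyloxy)methyl]-1-methyl-2-oxocyclohexane-1-carboxylate (both C3 epimers)
Conditions: LiN(i-Pr)2, THF, −78 °C; BnOCH2Cl, −78 → −20 °C
Reagents that add atoms: benzyl chloromethyl ether, ClCOCc1ccccc1
Why: C-alkylation of the only possible ketone enolate (towards C10, since C4 has no hydrogen) with a reactive α-chloro ether brings in C9 as a protected hydroxymethyl group; the new centre needs no control because C10 becomes trigonal in step 4.

Step 4
Reactants: 5 methyl (1S)-3-[(benzyloxy)methyl]-1-methyl-2-oxocyclohexane-1-carboxylate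
Product: 6 methyl (1S)-3-[(benzyloxy)methyl]-1-methyl-2-{[(trifluoromethyl)sulfonyl]oxy}cyclohex-2-ene-1-carboxylate
Conditions: KN(SiMe3)2, THF, −78 °C; 2-[N,N-bis(trifluoromethylsulfonyl)amino]-5-chloropyridine, −78 °C
Reagents that add atoms: 2-[N,N-bis(trifluoromethylsulfonyl)amino]-5-chloropyridine, Clc1ccc(N(S(=O)(=O)C(F)(F)F)S(=O)(=O)C(F)(F)F)nc1
Why: O-sulfonylation of a potassium enolate with an N-aryl triflimide (enol triflate formation); only C10 can be deprotonated, and the very reactive pyridyl triflimide should trap the enolate at −78 °C before it can expel benzyl oxide.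

Step 5
Reactants: 6 methyl (1S)-3-[(benzyloxy)methyl]-1-methyl-2-{[(trifluoromethyl)sulfonyl]oxy}cyclohex-2-ene-1-carboxylate
Product: 7 methyl (1S)-3-[(benzyloxy)methyl]-2-formyl-1-methylcyclohex-2-ene-1-carboxylate
Conditions: Pd(PPh3)4 (5 mol %), LiCl, CO (3 atm), Bu3SnH (slow addition), THF, 50 °C
Reagents that add atoms: carbon monoxide, [C-]#[O+]
Why: Palladium-catalysed reductive carbonylation (formylation) of an enol triflate by oxidative addition, CO insertion and hydride transfer from tin; slow addition of the hydride under CO pressure keeps direct reduction of the vinylpalladium species down.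

Step 6
Reactants: 7 methyl (1S)-3-[(benzyloxy)methyl]-2-formyl-1-methylcyclohex-2-ene-1-carboxylate
Product: 9 methyl (1S,2R,3S)-3-[(benzyloxy)methyl]-2-formyl-1,3-dimethylcyclohexane-1-carboxylate, via silyl enol ether 8 (not isolated)
Conditions: Me2CuLi, Me3SiCl, THF, −78 → −30 °C; then 1 M HCl, THF, 0 °C
Reagents that add atoms: lithium dimethylcuprate, [Li+].C[Cu-]C
Why: Silyl-chloride-accelerated conjugate addition of a Gilman cuprate to a β,β-disubstituted enal; the methyl group should enter C10 axially on the ester face, because the chair-like transition state places the smaller CO2Me of C4 (not its methyl) syn-axial to the incoming copper and lithium bound to that ester points the same way, which makes C20 cis to C19. Silyl enol ether 8 is then protonated at C5 on the α face, anti to the two β-axial groups, so the formyl group ends equatorial and trans to C9, which is also the more stable epimer.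

Step 7
Reactants: 9 methyl (1S,2R,3S)-3-[(benzyloxy)methyl]-2-formyl-1,3-dimethylcyclohexane-1-carboxylate
Product: 10 methyl (1S,2R,3S)-3-[(benzyloxy)methyl]-1,3-dimethyl-2-[(1E)-3-oxobut-1-en-1-yl]cyclohexane-1-carboxylate
Conditions: (MeO)2P(O)CH2C(O)CH3, LiCl, DBU, MeCN, rt
Reagents that add atoms: dimethyl (2-oxopropyl)phosphonate, COP(=O)(CC(C)=O)OC
Why: Horner–Wadsworth–Emmons olefination under Masamune–Roush conditions; the small, nucleophilic phosphonate anion should reach the hindered C6 aldehyde and give the E enone, and the mild base can only move C5 towards the equatorial (desired) arrangement.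

Step 8
Reactants: 10 methyl (1S,2R,3S)-3-[(benzyloxy)methyl]-1,3-dimethyl-2-[(1E)-3-oxobut-1-en-1-yl]cyclohexane-1-carboxylate
Product: 11 methyl (1S,2R,3S)-3-(hydroxymethyl)-1,3-dimethyl-2-(3-oxobutyl)cyclohexane-1-carboxylate
Conditions: H2 (1 atm), 10% Pd/C, EtOAc–EtOH, rt
Reagents that add atoms: none
Why: Heterogeneous hydrogenation saturates the C6=C7 bond of the enone and hydrogenolyses the benzyl ether in one operation, while ketone and ester stay; the freed C9 hydroxyl is trans to the C19 ester and cannot lactonise.

Step 9
Reactants: 11 methyl (1S,2R,3S)-3-(hydroxymethyl)-1,3-dimethyl-2-(3-oxobutyl)cyclohexane-1-carboxylate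
Product: 12 methyl (1S,2R,3S)-3-formyl-1,3-dimethyl-2-(3-oxobutyl)cyclohexane-1-carboxylate
Conditions: Dess–Martin periodinane, CH2Cl2, rt
Reagents that add atoms: none
Why: Dess–Martin oxidation of the neopentyl primary alcohol; the aldehyde has no α-hydrogen, and the neutral medium avoids an aldol reaction with the methyl ketone.

Step 10
Reactants: 12 methyl (1S,2R,3S)-3-formyl-1,3-dimethyl-2-(3-oxobutyl)cyclohexane-1-carboxylate
Product: 13 methyl (1S,2R,3R)-3-[(1E)-3-methoxy-3-oxoprop-1-en-1-yl]-1,3-dimethyl-2-(3-oxobutyl)cyclohexane-1-carboxylate
Conditions: Ph3P=CHCO2Me, toluene, 90 °C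
Reagents that add atoms: methyl (triphenylphosphoranylidene)acetate, COC(=O)C=P(c1ccccc1)(c1ccccc1)c1ccccc1
Why: Wittig reaction of a stabilised ylide: it reacts with the aldehyde and not with the ketone, gives the E enoate, and is not basic enough to enolise the methyl ketone.

Step 11
Reactants: 13 methyl (1S,2R,3R)-3-[(1E)-3-methoxy-3-oxoprop-1-en-1-yl]-1,3-dimethyl-2-(3-oxobutyl)cyclohexane-1-carboxylate
Product: 14 dimethyl 8α-hydroxy-13,14,15,16-tetranorlabdane-12,19-dioate [methyl (1S,4aS,5R,6R,8aR)-6-hydroxy-5-(2-methoxy-2-oxoethyl)-1,4a,6-trimethyldecahydronaphthalene-1-carboxylate]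
Conditions: SmI2 (2.5 equiv), HMPA (10 equiv), t-BuOH (2 equiv), THF, −78 → −20 °C; cold sat. aq. NH4Cl
Reagents that add atoms: none
Why: Divalent samarium, made more reducing and bulkier by HMPA, gives one electron to the C8 ketone; the ketyl carbon adds to C9, the β-carbon of the enoate, the α-ester radical takes a second electron, and t-BuOH protonates the samarium enolate (if the enoate were reduced first, the same C8–C9 bond would result). The closest known reaction type is the SmI2-promoted ketyl–olefin cyclization of ketones tethered to α,β-unsaturated esters, which gives 2-hydroxycycloalkylacetates. Ring B closes in a 6-exo-trig mode, and because the two tethers are trans-diequatorial on C5 and C10, only a chair that becomes the trans-decalin is within reach. C9 is set by the enoate staying equatorial on the forming ring, so that C11 ends β and H9 axial; the other rotamer would push C11 against the axial hydrogens on C5 and C7. C8 is set by the samarium-bound oxygen, the largest group on the ketyl carbon, taking the equatorial site anti to the enoate (which also minimises dipole repulsion), leaving the C17 methyl axial and giving the 8α-hydroxyl. Chemoselectivity is needed against plain reduction of the ketone or the enoate and against attack on the C19 ester: the nucleophilic ketyl and the electron-poor alkene are polarity-matched and intramolecular, the weak proton donor lets the ketyl live until it has cyclised, and the hindered axial ester is not reduced by SmI2. Face selectivity at C8 is the point the substrate secures least well, because the favoured chair places C17 syn-diaxial to C20. The cold, buffered quench keeps the trans-diequatorial hydroxy ester open for step 12.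

Step 12
Reactants: 14 dimethyl 8α-hydroxy-13,14,15,16-tetranorlabdane-12,19-dioate
Product: 15 dimethyl 8α-(triethylsilyloxy)-13,14,15,16-tetranorlabdane-12,19-dioate
Conditions: Et3SiOTf, 2,6-lutidine, CH2Cl2, −78 → 0 °C
Reagents that add atoms: triethylsilyl trifluoromethanesulfonate, CC[Si](CC)(CC)OS(=O)(=O)C(F)(F)F
Why: Silylation of a tertiary alcohol with a silyl triflate and a hindered base; masking O8 now stops closure onto the C12 ester and, later, displacement of the C12 iodide by O8.

Step 13
Reactants: 15 dimethyl 8α-(triethylsilyloxy)-13,14,15,16-tetranorlabdane-12,19-dioate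
Product: 16 8α-(triethylsilyloxy)-13,14,15,16-tetranorlabdane-12,19-diol
Conditions: LiAlH4, THF, 0 → 45 °C
Reagents that add atoms: none
Why: Hydride reduction of both esters to primary alcohols; the axial, neopentyl C19 ester needs the strong reagent and gentle warming, and the tertiary silyl ether is inert to hydride.

Step 14
Reactants: 16 8α-(triethylsilyloxy)-13,14,15,16-tetranorlabdane-12,19-diol
Product: 17 12-iodo-8α-(triethylsilyloxy)-13,14,15,16-tetranorlabdan-19-ol
Conditions: I2 (1.1 equiv), PPh3, imidazole, CH2Cl2, 0 °C
Reagents that add atoms: iodine, II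
Why: Appel-type iodination; displacement of the alkoxyphosphonium group by iodide is an SN2 process, fast at the unhindered C12 and very slow at the neopentyl, axial C19, so one equivalent of reagent should take C12 only.

Step 15
Reactants: 18 chloroprene (2-chlorobuta-1,3-diene)
Product: 19 buta-1,3-dien-2-ylmagnesium chloride (THF solution, titrated and used at once)
Conditions: Mg, BrCH2CH2Br (activator), ZnCl2 (cat.), THF, reflux
Reagents that add atoms: magnesium, [Mg]
Why: Grignard formation from a vinylic chloride, made possible by entrainment and a little ZnCl2; the dienyl reagent is the C13–C16 unit as a nucleophile.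

Step 16
Reactants: 17 12-iodo-8α-(triethylsilyloxy)-13,14,15,16-tetranorlabdan-19-ol; 19 buta-1,3-dien-2-ylmagnesium chloride
Product: 20 8α-(triethylsilyloxy)labda-13(16),14-dien-19-ol
Conditions: 19 (3 equiv), Li2CuCl4 (5 mol %), THF, −20 → 0 °C
Reagents that add atoms: none
Why: Copper-catalysed cross-coupling of a primary alkyl iodide with an alkenyl Grignard reagent forms C12–C13; the first equivalent of 19 only deprotonates the C19 hydroxyl, and the silyl ether at O8 cannot attack C12.

Step 17
Reactants: 20 8α-(triethylsilyloxy)labda-13(16),14-dien-19-ol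
Product: 21 8α-(triethylsilyloxy)labda-13(16),14-dien-19-yl 2-[bis(2,2,2-trifluoroethoxy)phosphoryl]acetate
Conditions: (CF3CH2O)2P(O)CH2CO2H, DCC, DMAP (cat.), CH2Cl2, 0 °C → rt
Reagents that add atoms: 2-[bis(2,2,2-trifluoroethoxy)phosphoryl]acetic acid, OC(=O)CP(=O)(OCC(F)(F)F)OCC(F)(F)F
Why: Steglich esterification; the phosphonoacetic acid is activated easily by the carbodiimide and should acylate even the neopentyl C19 hydroxyl, the only free hydroxyl in 20.

Step 18
Reactants: 22 4-hydroxybenzaldehyde
Product: 23 4-[(tert-butyldimethylsilyl)oxy]benzaldehyde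
Conditions: t-BuMe2SiCl, imidazole, DMF, rt
Reagents that add atoms: tert-butyldimethylsilyl chloride, CC(C)(C)[Si](C)(C)Cl
Why: Silylation of the phenol; a free phenoxide would quench the phosphonate anion and deactivate the aldehyde in step 19.

Step 19
Reactants: 21 8α-(triethylsilyloxy)labda-13(16),14-dien-19-yl 2-[bis(2,2,2-trifluoroethoxy)phosphoryl]acetate; 23 4-[(tert-butyldimethylsilyl)oxy]benzaldehyde
Product: 24 8α-(triethylsilyloxy)labda-13(16),14-dien-19-yl (2Z)-3-{4-[(tert-butyldimethylsilyl)oxy]phenyl}prop-2-enoate
Conditions: KN(SiMe3)2, 18-crown-6, THF, −78 °C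
Reagents that add atoms: none
Why: Still–Gennari olefination: with trifluoroethyl phosphonates and a dissociated potassium counter-ion the first adduct collapses faster than it equilibrates, so the aromatic aldehyde should give the Z cinnamate under kinetic control; making the Z bond on the substrate avoids activating a Z acid.

Step 20
Reactants: 24 8α-(triethylsilyloxy)labda-13(16),14-dien-19-yl (2Z)-3-{4-[(tert-butyldimethylsilyl)oxy]phenyl}prop-2-enoate
Product: 25 8α-hydroxylabda-13(16),14-dien-19-yl (2Z)-3-(4-hydroxyphenyl)prop-2-enoate (CNP0197278.1)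
Conditions: HF·pyridine, pyridine, THF, 0 °C → rt, in the dark
Reagents that add atoms: none
Why: Fluoride-mediated desilylation removes the aryl silyl ether and the tertiary triethylsilyl ether together; the buffered, non-basic medium avoids phenoxide-assisted Z to E isomerisation, ester cleavage and dehydration at C8.

## Compound list

1 | methyl 2-oxocyclohexane-1-carboxylate | COC(=O)C1CCCCC1=O | starting material
2 | methyl 2-{[(2S)-1-tert-butoxy-3-methyl-1-oxobutan-2-yl]amino}cyclohex-1-ene-1-carboxylate | COC(=O)C1=C(N[C@@H](C(C)C)C(=O)OC(C)(C)C)CCCC1 | intermediate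
3 | methyl (1S)-2-{[(2S)-1-tert-butoxy-3-methyl-1-oxobutan-2-yl]imino}-1-methylcyclohexane-1-carboxylate | CC(C)[C@@H](C(=O)OC(C)(C)C)N=C1CCCC[C@]1(C)C(=O)OC | intermediate (not isolated)
4 | methyl (1S)-1-methyl-2-oxocyclohexane-1-carboxylate | O=C1CCCC[C@]1(C)C(=O)OC | intermediate
5 | methyl (1S)-3-[(benzyloxy)methyl]-1-methyl-2-oxocyclohexane-1-carboxylate (C3 epimers) | O=C1C(COCc2ccccc2)CCC[C@]1(C)C(=O)OC | intermediate
6 | methyl (1S)-3-[(benzyloxy)methyl]-1-methyl-2-{[(trifluoromethyl)sulfonyl]oxy}cyclohex-2-ene-1-carboxylate | O=S(=O)(OC1=C(COCc2ccccc2)CCC[C@]1(C)C(=O)OC)C(F)(F)F | intermediate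
7 | methyl (1S)-3-[(benzyloxy)methyl]-2-formyl-1-methylcyclohex-2-ene-1-carboxylate | O=CC1=C(COCc2ccccc2)CCC[C@]1(C)C(=O)OC | intermediate
8 | methyl (1S,3S)-3-[(benzyloxy)methyl]-1,3-dimethyl-2-{[(trimethylsilyl)oxy]methylidene}cyclohexane-1-carboxylate | c1ccccc1COC[C@@]2(C)CCC[C@](C)(C(=O)OC)C2=CO[Si](C)(C)C | intermediate (not isolated)
9 | methyl (1S,2R,3S)-3-[(benzyloxy)methyl]-2-formyl-1,3-dimethylcyclohexane-1-carboxylate | c1ccccc1COC[C@@]2(C)CCC[C@](C)(C(=O)OC)[C@@H]2C=O | intermediate
10 | methyl (1S,2R,3S)-3-[(benzyloxy)methyl]-1,3-dimethyl-2-[(1E)-3-oxobut-1-en-1-yl]cyclohexane-1-carboxylate | c1ccccc1COC[C@@]2(C)CCC[C@](C)(C(=O)OC)[C@@H]2/C=C/C(C)=O | intermediate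
11 | methyl (1S,2R,3S)-3-(hydroxymethyl)-1,3-dimethyl-2-(3-oxobutyl)cyclohexane-1-carboxylate | OC[C@@]1(C)CCC[C@](C)(C(=O)OC)[C@@H]1CCC(C)=O | intermediate
12 | methyl (1S,2R,3S)-3-formyl-1,3-dimethyl-2-(3-oxobutyl)cyclohexane-1-carboxylate | O=C[C@@]1(C)CCC[C@](C)(C(=O)OC)[C@@H]1CCC(C)=O | intermediate
13 | methyl (1S,2R,3R)-3-[(1E)-3-methoxy-3-oxoprop-1-en-1-yl]-1,3-dimethyl-2-(3-oxobutyl)cyclohexane-1-carboxylate | COC(=O)/C=C/[C@@]1(C)CCC[C@](C)(C(=O)OC)[C@@H]1CCC(C)=O | intermediate
14 | dimethyl 8α-hydroxy-13,14,15,16-tetranorlabdane-12,19-dioate | COC(=O)C[C@@H]1[C@@]2(C)CCC[C@](C)(C(=O)OC)[C@@H]2CC[C@@]1(C)O | intermediate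
15 | dimethyl 8α-(triethylsilyloxy)-13,14,15,16-tetranorlabdane-12,19-dioate | COC(=O)C[C@@H]1[C@@]2(C)CCC[C@](C)(C(=O)OC)[C@@H]2CC[C@@]1(C)O[Si](CC)(CC)CC | intermediate
16 | 8α-(triethylsilyloxy)-13,14,15,16-tetranorlabdane-12,19-diol | OCC[C@@H]1[C@@]2(C)CCC[C@](C)(CO)[C@@H]2CC[C@@]1(C)O[Si](CC)(CC)CC | intermediate
17 | 12-iodo-8α-(triethylsilyloxy)-13,14,15,16-tetranorlabdan-19-ol | ICC[C@@H]1[C@@]2(C)CCC[C@](C)(CO)[C@@H]2CC[C@@]1(C)O[Si](CC)(CC)CC | intermediate
18 | chloroprene (2-chlorobuta-1,3-diene) | C=CC(Cl)=C | starting material
19 | buta-1,3-dien-2-ylmagnesium chloride | C=CC(=C)[Mg]Cl | intermediate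
20 | 8α-(triethylsilyloxy)labda-13(16),14-dien-19-ol | C=CC(=C)CC[C@@H]1[C@@]2(C)CCC[C@](C)(CO)[C@@H]2CC[C@@]1(C)O[Si](CC)(CC)CC | intermediate
21 | 8α-(triethylsilyloxy)labda-13(16),14-dien-19-yl 2-[bis(2,2,2-trifluoroethoxy)phosphoryl]acetate | C=CC(=C)CC[C@@H]1[C@@]2(C)CCC[C@](C)(COC(=O)CP(=O)(OCC(F)(F)F)OCC(F)(F)F)[C@@H]2CC[C@@]1(C)O[Si](CC)(CC)CC | intermediate
22 | 4-hydroxybenzaldehyde | O=Cc1ccc(O)cc1 | starting material
23 | 4-[(tert-butyldimethylsilyl)oxy]benzaldehyde | O=Cc1ccc(O[Si](C)(C)C(C)(C)C)cc1 | intermediate
24 | 8α-(triethylsilyloxy)labda-13(16),14-dien-19-yl (2Z)-3-{4-[(tert-butyldimethylsilyl)oxy]phenyl}prop-2-enoate | C=CC(=C)CC[C@@H]1[C@@]2(C)CCC[C@](C)(COC(=O)/C=C\c3ccc(O[Si](C)(C)C(C)(C)C)cc3)[C@@H]2CC[C@@]1(C)O[Si](CC)(CC)CC | intermediate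
25 | 8α-hydroxylabda-13(16),14-dien-19-yl (2Z)-3-(4-hydroxyphenyl)prop-2-enoate, (4S,5R,8R,9R,10S) | C=CC(=C)CC[C@@H]1[C@@]2(C)CCC[C@](C)(COC(=O)/C=C\c3ccc(O)cc3)[C@@H]2CC[C@@]1(C)O | target

## Step count and least certain steps

Total: 20 steps. Longest linear sequence: 18 steps (steps 1–14, 16, 17, 19, 20, from 1 to 25). Steps 15 and 18 are one-step side branches.

**Step 11 (key step).**
- What may go wrong: loss of face selectivity at C8, because the chair with the oxygen axial escapes the syn-diaxial contact between C17 and C20. The HMPA-activated reagent may also reduce the enoate before the ring closes.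
- Fallback (sets out from 13, returns at 14): ring closure and oxygenation of C8 are separated. 13 is treated with KN(SiMe3)2 and the 5-chloropyridyl triflimide at −78 °C to give the kinetic enol triflate of the methyl ketone, methyl (1S,2R,3R)-3-[(1E)-3-methoxy-3-oxoprop-1-en-1-yl]-1,3-dimethyl-2-(3-{[(trifluoromethyl)sulfonyl]oxy}but-3-en-1-yl)cyclohexane-1-carboxylate F1. A reductive 6-exo Heck cyclization (Pd(OAc)2, PPh3, HCO2Na, DMF, 80 °C) joins C8 to C9 and should give dimethyl 13,14,15,16-tetranorlabd-8(17)-ene-12,19-dioate F2 with the C9 arm equatorial. Mukaiyama hydration (Mn(dpm)3, PhSiH3, O2, i-PrOH, then P(OEt)3) then generates the tertiary C8 radical; oxygen should be taken up from the equatorial α side, away from the axial C20 methyl, which returns 14.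

**Step 6.**
- What may go wrong: poor or reversed facial selectivity at C10, because the two groups on C4 differ little in size. The tetrasubstituted enal may also react sluggishly or by 1,2-addition.
- Fallback (sets out from 4, returns at 13): the order of introduction at C10 is inverted. This is the right answer if the nucleophile turns out to enter trans to the ester. 4 is methylated (LiN(i-Pr)2, MeI) to methyl (1S)-1,3-dimethyl-2-oxocyclohexane-1-carboxylate F3. This is converted as in step 4 into methyl (1S)-1,3-dimethyl-2-{[(trifluoromethyl)sulfonyl]oxy}cyclohex-2-ene-1-carboxylate F4 and formylated as in step 5 to methyl (1S)-2-formyl-1,3-dimethylcyclohex-2-ene-1-carboxylate F5. (CH2=CH)2CuLi then delivers C9 and should give, after protonation, methyl (1S,2R,3R)-3-ethenyl-2-formyl-1,3-dimethylcyclohexane-1-carboxylate F6. Olefination as in step 7 gives methyl (1S,2R,3R)-3-ethenyl-1,3-dimethyl-2-[(1E)-3-oxobut-1-en-1-yl]cyclohexane-1-carboxylate F7. 1,4-Reduction with [(Ph3P)CuH]6 leaves the vinyl group and gives methyl (1S,2R,3R)-3-ethenyl-1,3-dimethyl-2-(3-oxobutyl)cyclohexane-1-carboxylate F8. Cross-metathesis with methyl acrylate (second-generation Hoveyda–Grubbs catalyst, toluene, 80 °C) returns 13.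

**Step 4.**
- What may go wrong: β-elimination of benzyl oxide from the enolate before it is sulfonylated. O-alkylation in step 3 would feed the same problem.
- Fallback (sets out from 4, returns at 7): C9 is brought in after the enal exists, so no enolate with a β-alkoxy group is needed. 4 is converted (KN(SiMe3)2, the same triflimide) into methyl (1S)-1-methyl-2-{[(trifluoromethyl)sulfonyl]oxy}cyclohex-2-ene-1-carboxylate F9 and formylated as in step 5 to methyl (1S)-2-formyl-1-methylcyclohex-2-ene-1-carboxylate F10. Conjugate addition of the benzyloxymethyl cuprate (from Bu3SnCH2OBn, n-BuLi and CuBr·SMe2) with Me3SiCl gives methyl (1S)-3-[(benzyloxy)methyl]-1-methyl-2-{[(trimethylsilyl)oxy]methylidene}cyclohexane-1-carboxylate F11. Saegusa–Ito oxidation (Pd(OAc)2, MeCN) can only eliminate towards C10 and returns 7.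

**Step 5.**
- What may go wrong: slow oxidative addition at the tetrasubstituted triflate and direct reduction of the vinylpalladium intermediate instead of CO insertion.
- Fallback (sets out from 6, returns at 7): the formyl carbon is introduced as a vinyl group. Stille coupling of 6 with Bu3SnCH=CH2 (Pd(PPh3)4, LiCl, THF, reflux) gives methyl (1S)-3-[(benzyloxy)methyl]-2-ethenyl-1-methylcyclohex-2-ene-1-carboxylate F12. Lemieux–Johnson cleavage (OsO4 cat., NaIO4, 2,6-lutidine, dioxane–water) of the terminal double bond, which is far more accessible than the tetrasubstituted ring alkene, returns 7.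

**Step 16.**
- What may go wrong: decay or polymerisation of the dienyl Grignard reagent, and reduction or elimination of the iodide in place of coupling.
- Fallback (sets out from 17, returns at 20): the diene is built from an alkyne. 17 is alkylated with LiC≡CH·H2NCH2CH2NH2 (DMSO, rt, excess to cover the free hydroxyl) to give 8α-(triethylsilyloxy)-15,16-dinorlabd-13-yn-19-ol F13. Ene–yne cross-metathesis with ethene (second-generation Grubbs catalyst, 1 atm, CH2Cl2, 40 °C) turns the terminal alkyne into the 2-substituted buta-1,3-diene and returns 20.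

## Further compounds

F1 | step 11 | methyl (1S,2R,3R)-3-[(1E)-3-methoxy-3-oxoprop-1-en-1-yl]-1,3-dimethyl-2-(3-{[(trifluoromethyl)sulfonyl]oxy}but-3-en-1-yl)cyclohexane-1-carboxylate | COC(=O)/C=C/[C@@]1(C)CCC[C@](C)(C(=O)OC)[C@@H]1CCC(=C)OS(=O)(=O)C(F)(F)F
F2 | step 11 | dimethyl 13,14,15,16-tetranorlabd-8(17)-ene-12,19-dioate | COC(=O)C[C@@H]1[C@@]2(C)CCC[C@](C)(C(=O)OC)[C@@H]2CCC1=C
F3 | step 6 | methyl (1S)-1,3-dimethyl-2-oxocyclohexane-1-carboxylate (C3 epimers) | O=C1C(C)CCC[C@]1(C)C(=O)OC
F4 | step 6 | methyl (1S)-1,3-dimethyl-2-{[(trifluoromethyl)sulfonyl]oxy}cyclohex-2-ene-1-carboxylate | O=S(=O)(OC1=C(C)CCC[C@]1(C)C(=O)OC)C(F)(F)F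
F5 | step 6 | methyl (1S)-2-formyl-1,3-dimethylcyclohex-2-ene-1-carboxylate | O=CC1=C(C)CCC[C@]1(C)C(=O)OC
F6 | step 6 | methyl (1S,2R,3R)-3-ethenyl-2-formyl-1,3-dimethylcyclohexane-1-carboxylate | C=C[C@@]1(C)CCC[C@](C)(C(=O)OC)[C@@H]1C=O
F7 | step 6 | methyl (1S,2R,3R)-3-ethenyl-1,3-dimethyl-2-[(1E)-3-oxobut-1-en-1-yl]cyclohexane-1-carboxylate | C=C[C@@]1(C)CCC[C@](C)(C(=O)OC)[C@@H]1/C=C/C(C)=O
F8 | step 6 | methyl (1S,2R,3R)-3-ethenyl-1,3-dimethyl-2-(3-oxobutyl)cyclohexane-1-carboxylate | C=C[C@@]1(C)CCC[C@](C)(C(=O)OC)[C@@H]1CCC(C)=O
F9 | step 4 | methyl (1S)-1-methyl-2-{[(trifluoromethyl)sulfonyl]oxy}cyclohex-2-ene-1-carboxylate | O=S(=O)(OC1=CCCC[C@]1(C)C(=O)OC)C(F)(F)F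
F10 | step 4 | methyl (1S)-2-formyl-1-methylcyclohex-2-ene-1-carboxylate | O=CC1=CCCC[C@]1(C)C(=O)OC
F11 | step 4 | methyl (1S)-3-[(benzyloxy)methyl]-1-methyl-2-{[(trimethylsilyl)oxy]methylidene}cyclohexane-1-carboxylate (C3 epimers) | c1ccccc1COCC2CCC[C@](C)(C(=O)OC)C2=CO[Si](C)(C)C
F12 | step 5 | methyl (1S)-3-[(benzyloxy)methyl]-2-ethenyl-1-methylcyclohex-2-ene-1-carboxylate | C=CC1=C(COCc2ccccc2)CCC[C@]1(C)C(=O)OC
F13 | step 16 | 8α-(triethylsilyloxy)-15,16-dinorlabd-13-yn-19-ol | C#CCC[C@@H]1[C@@]2(C)CCC[C@](C)(CO)[C@@H]2CC[C@@]1(C)O[Si](CC)(CC)CC
A1 | alternative 1 | 3β-hydroxy-19-(tert-butyldiphenylsilyloxy)-13,14,15,16-tetranorlabdan-12,8α-olide | O=C3C[C@@H]1[C@@]2(C)CC[C@H](O)[C@](C)(CO[Si](c4ccccc4)(c4ccccc4)C(C)(C)C)[C@@H]2CC[C@@]1(C)O3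
A2 | alternative 1 | (3E,7E)-10-[(2S,3R)-3-{[(tert-butyldiphenylsilyl)oxy]methyl}-3-methyloxiran-2-yl]-4,8-dimethyldeca-3,7-dienoic acid | OC(=O)C/C=C(\C)CC/C=C(\C)CC[C@@H]1O[C@]1(C)CO[Si](c2ccccc2)(c2ccccc2)C(C)(C)C
A3 | alternative 2 | dimethyl 12-(tert-butyldimethylsilyloxy)-8,8-(ethylenedioxy)-13,14,15,16,17-pentanorlabd-1-ene-18,19-dioate (trans-fused octalin gem-diester) | CC(C)(C)[Si](C)(C)OCC[C@@H]1[C@@]2(C)C=CCC(C(=O)OC)(C(=O)OC)[C@@H]2CCC15OCCO5
A4 | alternative 2 | dimethyl 2-[3-(2-{(3R,4E)-1-[(tert-butyldimethylsilyl)oxy]-4-methylhepta-4,6-dien-3-yl}-1,3-dioxolan-2-yl)propylidene]propanedioate | COC(=O)C(C(=O)OC)=CCCC1(OCCO1)[C@H](CCO[Si](C)(C)C(C)(C)C)/C(C)=C/C=C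
A5 | alternative 3 | 19-(tert-butyldiphenylsilyloxy)-8α-hydroxy-11,12,13,14,15,16-hexanorlabdan-9-one | O=C1[C@@]2(C)CCC[C@](C)(CO[Si](c3ccccc3)(c3ccccc3)C(C)(C)C)[C@@H]2CC[C@@]1(C)O
A6 | alternative 3 | 1-[(1R,3aS,4S,7aS)-4-{[(tert-butyldiphenylsilyl)oxy]methyl}-1-hydroxy-4,7a-dimethyloctahydro-1H-inden-1-yl]ethan-1-one | CC(=O)[C@]2(O)[C@@]1(C)CCC[C@](C)(CO[Si](c3ccccc3)(c3ccccc3)C(C)(C)C)[C@@H]1CC2
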